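The target is cut at ring A of unit B, the (2S,3R,4R) flavan: its C7, C8 and C8a oxygens sit in a row and C4a carries the only carbon substituent, the pattern delivered by a 2,3-dialkoxy-4-alkenylcyclobutenone. One operation couples a squarate-derived chlorocyclobutenone with an (E)-alkenylstannane and turns the adduct, by ring opening and electrocyclisation, into the C8a phenol placed ortho to the chain. The stannane already holds unit A, the interflavanyl C4–O–C4 ether and C2–C4 of unit B; both units come from one syn-glycolate aldol adduct. Mitsunobu closure and hydrogenolysis finish the synthesis.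

Key step: step 21

Conventions: flavan numbering (C2, C3, C4, C4a, C5–C8, C8a) is used for both units; unit A is the (2R,3R,4R) all-cis flavan, unit B the (2S,3R,4R) 2,3-trans-3,4-cis flavan.
Assumption: the (Ra,R,R) enantiomer of the binaphthol-derived N,N-bis(1-phenylethyl)phosphoramidite is taken as the one that gives the R-configured branched ether in step 14; if the sense is the opposite, its mirror image is used.
Remark: alkoxides and other salts formed by simple deprotonation are treated as the ionised form of the reactant and carry no number of their own.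

Step 1
Reactants: 1 (S)-4-benzyloxazolidin-2-one; 2 (benzyloxy)acetyl chloride
Product: 3 (S)-4-benzyl-3-[(benzyloxy)acetyl]oxazolidin-2-one
Conditions: n-BuLi, THF, −78 °C; then 2, −78 → 0 °C
Reagents that add atoms: none
Why: N-acylation of the lithiated oxazolidinone by the acid chloride gives the imide; no stereocentre is formed.

Step 2
Reactants: 3 glycolyl imide; 4 4-(benzyloxy)benzaldehyde
Product: 6 syn-aldol adduct (S)-4-benzyl-3-[(2S,3R)-2-(benzyloxy)-3-[4-(benzyloxy)phenyl]-3-hydroxypropanoyl]oxazolidin-2-one, via boron enolate 5 (not isolated)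
Conditions: Bu2BOTf, Et3N, CH2Cl2, −78 → 0 °C; 4, −78 → 0 °C; then pH 7 buffer, MeOH, H2O2, 0 °C
Reagents that add atoms: none
Why: Evans syn-aldol reaction, in which the Z boron enolate adds through a closed chair (Zimmerman–Traxler) transition state on the face away from the auxiliary benzyl group, setting C2 as S and C3 as R (the later C3 and C2 of both flavan units) with the two oxygens already differentiated.

Step 3
Reactants: 6 syn-aldol adduct
Product: 7 (2S,3R)-2-(benzyloxy)-3-[4-(benzyloxy)phenyl]-3-hydroxy-N-methoxy-N-methylpropanamide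
Conditions: MeNH(OMe)·HCl, AlMe3, CH2Cl2, −20 → 0 °C
Reagents that add atoms: N,O-dimethylhydroxylamine hydrochloride, CNOC.Cl
Why: Aluminium-amide transamination of the imide, assisted by the free β-hydroxyl, gives the Weinreb amide and returns the auxiliary without touching either stereocentre.

Step 4
Reactants: 7 hydroxy Weinreb amide
Product: 8 (2S,3R)-2-(benzyloxy)-3-[4-(benzyloxy)phenyl]-N-methoxy-N-methyl-3-[(triethylsilyl)oxy]propanamide
Conditions: Et3SiCl, imidazole, DMF, 0 °C → rt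
Reagents that add atoms: chlorotriethylsilane, CC[Si](Cl)(CC)CC
Why: Silyl ether formation masks the benzylic oxygen (the later C2 oxygen) with a group that fluoride removes under neutral conditions.

Step 5
Reactants: 9 3-fluorobenzene-1,2-diol
Product: 10 1,2-bis(benzyloxy)-3-fluorobenzene
Conditions: BnBr, K2CO3, DMF, 60 °C
Reagents that add atoms: benzyl bromide, BrCc1ccccc1
Why: Double Williamson etherification of the catechol installs the same benzyl ethers used elsewhere, all of which fall in the last step.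

Step 6
Reactants: 10 1,2-bis(benzyloxy)-3-fluorobenzene; 8 silylated Weinreb amide
Product: 12 (2S,3R)-2-(benzyloxy)-1-[3,4-bis(benzyloxy)-2-fluorophenyl]-3-[4-(benzyloxy)phenyl]-3-[(triethylsilyl)oxy]propan-1-one, via aryllithium 11 (not isolated)
Conditions: 10, n-BuLi, THF, −78 °C; then 8, −78 → −60 °C; aq. NH4Cl
Reagents that add atoms: none
Why: Fluorine-directed ortho-lithiation (the most acidic ring proton lies next to fluorine, and −78 °C suppresses aryne formation and benzylic metalation) followed by Weinreb ketone synthesis, whose chelated tetrahedral adduct prevents over-addition and epimerisation.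

Step 7
Reactants: 12 aryl ketone
Product: 13 (1R,2R,3R)-2-(benzyloxy)-1-[3,4-bis(benzyloxy)-2-fluorophenyl]-3-[4-(benzyloxy)phenyl]-3-[(triethylsilyl)oxy]propan-1-ol
Conditions: Zn(BH4)2, Et2O, −30 → 0 °C
Reagents that add atoms: none
Why: Chelation-controlled reduction, in which zinc bridges the carbonyl and α-benzyloxy oxygens (Cram chelate; the silyl ether does not chelate) and hydride enters from the face of the α-hydrogen, gives the 1,2-anti alcohol with the new centre R (C4 of unit A).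

Step 8
Reactants: 13 anti alcohol
Product: 14 (1R,2S,3R)-2-(benzyloxy)-1-[3,4-bis(benzyloxy)-2-fluorophenyl]-3-[4-(benzyloxy)phenyl]propane-1,3-diol
Conditions: Bu4NF, THF, 0 °C
Reagents that add atoms: none
Why: Fluoride-mediated desilylation frees the C3 hydroxyl (the later O1 of unit A) without acid.

Step 9
Reactants: 14 fluoro diol
Product: 15 unit A alcohol (2R,3R,4R)-3,7,8-tris(benzyloxy)-2-[4-(benzyloxy)phenyl]chroman-4-ol
Conditions: KOt-Bu (2.5 equiv), DMF, 0 → 60 °C
Reagents that add atoms: none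
Why: Intramolecular nucleophilic aromatic substitution of fluoride by the C3 alkoxide closes the six-membered pyran ring (the C1 alkoxide cannot cyclise), and because the C–O bond at the benzylic carbon is never broken the syn-aldol relationship becomes 2,3-cis, giving the all-cis flavan-4-ol.

Step 10
Reactants: 8 silylated Weinreb amide
Product: 16 (2S,3R)-2-(benzyloxy)-3-[4-(benzyloxy)phenyl]-3-[(triethylsilyl)oxy]propanal
Conditions: i-Bu2AlH, THF, −78 °C; aq. sodium potassium tartrate
Reagents that add atoms: none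
Why: Hydride reduction of the Weinreb amide stops at the aldehyde because the aluminium-chelated hemiaminal survives until work-up.

Step 11
Reactants: 16 aldehyde
Product: 17 ethyl (2E,4R,5R)-4-(benzyloxy)-5-[4-(benzyloxy)phenyl]-5-[(triethylsilyl)oxy]pent-2-enoate
Conditions: (EtO)2P(O)CH2CO2Et, LiCl, DBU, MeCN, 0 °C → rt
Reagents that add atoms: triethyl phosphonoacetate, CCOC(=O)CP(=O)(OCC)OCC
Why: Horner–Wadsworth–Emmons olefination under the mild lithium chloride–amidine conditions should give the E-enoate without epimerising the α-alkoxy aldehyde.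

Step 12
Reactants: 17 enoate
Product: 18 (2E,4R,5R)-4-(benzyloxy)-5-[4-(benzyloxy)phenyl]-5-[(triethylsilyl)oxy]pent-2-en-1-ol
Conditions: i-Bu2AlH, CH2Cl2, −78 °C
Reagents that add atoms: none
Why: 1,2-Reduction of the conjugated ester by the aluminium hydride at low temperature gives the E-allylic alcohol.

Step 13
Reactants: 18 allylic alcohol
Product: 19 tert-butyl (2E,4R,5R)-4-(benzyloxy)-5-[4-(benzyloxy)phenyl]-5-[(triethylsilyl)oxy]pent-2-en-1-yl carbonate
Conditions: Boc2O, DMAP (cat.), CH2Cl2, 0 °C → rt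
Reagents that add atoms: di-tert-butyl dicarbonate, CC(C)(C)OC(=O)OC(=O)OC(C)(C)C
Why: Acylation of the primary alcohol gives the tert-butyl carbonate, chosen because the tert-butoxide released on ionisation is too hindered to compete as a nucleophile in step 14.

Step 14
Reactants: 15 unit A alcohol; 19 allylic carbonate
Product: 20 branched allyl ether (2R,3R,4R)-3,7,8-tris(benzyloxy)-2-[4-(benzyloxy)phenyl]-4-{[(3R,4R,5R)-4-(benzyloxy)-5-[4-(benzyloxy)phenyl]-5-[(triethylsilyl)oxy]pent-1-en-3-yl]oxy}chromane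
Conditions: 15, n-BuLi, THF, −78 → 0 °C; CuI; then [Ir(cod)Cl]2 (4 mol %), (Ra,R,R)-phosphoramidite (8 mol %), 19, THF, rt
Reagents that add atoms: none
Why: Iridium-catalysed allylic etherification, in which the cyclometalated iridium–phosphoramidite complex ionises the linear carbonate and directs the soft monovalent-copper alkoxide of 15 to the substituted allyl terminus anti to the metal, should give the branched ether with catalyst control of the new centre (R, the later C4 of unit B, anti to the neighbouring benzyloxy group) while C4 of unit A keeps its C–O bond.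

Step 15
Reactants: 20 branched allyl ether
Product: 22 (2S,3R,4R)-3-(benzyloxy)-4-[4-(benzyloxy)phenyl]-2-{[(2R,3R,4R)-3,7,8-tris(benzyloxy)-2-[4-(benzyloxy)phenyl]chroman-4-yl]oxy}-4-[(triethylsilyl)oxy]butanal, via vicinal diol 21 (not isolated)
Conditions: OsO4 (cat.), NaIO4, 2,6-lutidine, dioxane–H2O, rt
Reagents that add atoms: osmium tetroxide, O=[Os](=O)(=O)=O (delivers the aldehyde oxygen and is re-formed by sodium periodate, [Na+].[O-]I(=O)(=O)=O)
Why: Lemieux–Johnson oxidation (osmylation of the only alkene, then periodate cleavage) gives the α-alkoxy aldehyde, which is used crude to avoid epimerisation, the lutidine buffer protecting the silyl ether and the benzylic ether of unit A.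

Step 16
Reactants: 23 dibromomethane; 24 tributyltin chloride
Product: 26 tributyl(dibromomethyl)stannane, via dibromomethyllithium 25 (not isolated)
Conditions: LiN(i-Pr)2, THF–Et2O, −100 °C; then Bu3SnCl, −100 → −78 °C
Reagents that add atoms: none
Why: Deprotonation of dibromomethane gives the carbenoid, which is trapped by the tin chloride before it can decompose (stannylation of an α-halo organolithium).

Step 17
Reactants: 22 aldehyde; 26 tributyl(dibromomethyl)stannane
Product: 27 (E)-alkenylstannane tributyl[(1E,3R,4R,5R)-4-(benzyloxy)-5-[4-(benzyloxy)phenyl]-3-{[(2R,3R,4R)-3,7,8-tris(benzyloxy)-2-[4-(benzyloxy)phenyl]chroman-4-yl]oxy}-5-[(triethylsilyl)oxy]pent-1-en-1-yl]stannane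
Conditions: CrCl2, LiI, DMF–THF, rt, dark
Reagents that add atoms: none
Why: Takai-type olefination with the geminal dichromium species formed from 26 and divalent chromium should convert the aldehyde into the E-alkenylstannane under neutral conditions that leave the α-stereocentre intact.

Step 18
Reactants: 28 squaric acid
Product: 29 3,4-bis(benzyloxy)cyclobut-3-ene-1,2-dione
Conditions: BnOH, toluene, reflux, azeotropic removal of water
Reagents that add atoms: benzyl alcohol, OCc1ccccc1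
Why: Azeotropic esterification of the strongly acidic vinylogous diacid with benzyl alcohol gives the diester.

Step 19
Reactants: 29 dibenzyl squarate
Product: 30 2,3-bis(benzyloxy)-4-hydroxycyclobut-2-en-1-one (racemic)
Conditions: LiAlH(Ot-Bu)3, THF, −78 °C
Reagents that add atoms: none
Why: Selective 1,2-reduction of one of the two equivalent carbonyl groups by the hindered hydride at low temperature gives the hydroxycyclobutenone.

Step 20
Reactants: 30 hydroxycyclobutenone
Product: 31 2,3-bis(benzyloxy)-4-chlorocyclobut-2-en-1-one (racemic)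
Conditions: PPh3, CCl4, CH2Cl2, 0 °C → rt
Reagents that add atoms: carbon tetrachloride, ClC(Cl)(Cl)Cl
Why: Appel chlorination replaces the hydroxyl by chloride under neutral conditions, avoiding the acid that would expel benzyl alcohol; the racemic chloride is used fresh since its stereocentre disappears in step 21.

Step 21
Reactants: 27 (E)-alkenylstannane; 31 chlorocyclobutenone
Product: 35 2,3-bis(benzyloxy)-6-[(1R,2R,3R)-2-(benzyloxy)-3-[4-(benzyloxy)phenyl]-1-{[(2R,3R,4R)-3,7,8-tris(benzyloxy)-2-[4-(benzyloxy)phenyl]chroman-4-yl]oxy}-3-[(triethylsilyl)oxy]propyl]phenol, via alkenylcyclobutenone 32 (not isolated), via dienylketene 33 (not isolated), via cyclohexadienone 34 (not isolated)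
Conditions: Pd2(dba)3 (5 mol %), tri(2-furyl)phosphine (20 mol %), dioxane, 50 °C, then 90 °C
Reagents that add atoms: none
Why: Zerovalent palladium inserts into the allylic C–Cl bond of 31, the alkenyl group is transferred from tin with retention of the E geometry and reductive elimination at the hydrogen-bearing terminus gives 32 (Stille coupling); on warming, 32 undergoes conrotatory 4π ring opening to the dienylketene 33, thermal disrotatory 6π electrocyclisation joins the ketene carbon to the distal alkene carbon, and enolisation of 34 gives the arene. The closest known reaction type is the palladium-catalysed coupling of 4-chlorocyclobutenones with alkenylstannanes followed by ring expansion in situ to phenols. Ring A of unit B is closed by the 6π electrocyclisation (bond C4a–C8a) after the cross-coupling has made C5–C6: the ketene carbonyl becomes the C8a hydroxyl, the two benzyloxy carbons become C8 and C7, the former CHCl carbon becomes C6 and the two stannane carbons become C5 and C4a. No stereocentre is formed, and the three centres of the chain and the three of unit A stay untouched because the medium is neutral. The step needs regioselectivity (fixed by the connectivity of the electrocyclisation and by coupling at the unsubstituted allyl terminus), productive torquoselectivity (ring opening is reversible, so only the inward-rotated dienylketene is drained to the arene) and chemoselectivity for the C–Cl bond over the benzyl ethers and the acid-labile C4–O bond of unit A (secured by the mild ligand and the absence of acid or base).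

Step 22
Reactants: 35 phenol
Product: 36 2,3-bis(benzyloxy)-6-[(1R,2S,3R)-2-(benzyloxy)-3-[4-(benzyloxy)phenyl]-3-hydroxy-1-{[(2R,3R,4R)-3,7,8-tris(benzyloxy)-2-[4-(benzyloxy)phenyl]chroman-4-yl]oxy}propyl]phenol
Conditions: Bu4NF, AcOH, THF, 0 °C → rt
Reagents that add atoms: none
Why: Buffered fluoride desilylation removes the triethylsilyl ether selectively and exposes the C2 hydroxyl of unit B.

Step 23
Reactants: 36 phenol alcohol
Product: 37 (2R,3R,4R)-3,7,8-tris(benzyloxy)-2-[4-(benzyloxy)phenyl]-4-{[(2S,3R,4R)-3,7,8-tris(benzyloxy)-2-[4-(benzyloxy)phenyl]chroman-4-yl]oxy}chromane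
Conditions: PPh3, DIAD, THF, 0 °C → rt
Reagents that add atoms: none
Why: Intramolecular Mitsunobu etherification, in which the phenol displaces the activated benzylic oxygen in an SN2 6-exo closure with inversion, turns C2 from R into S and gives the 2,3-trans-3,4-cis pyran ring of unit B.

Step 24
Reactants: 37 octabenzyl ether
Product: 38 (2R,3R,4R)-2-(4-hydroxyphenyl)-4-{[(2S,3R,4R)-3,7,8-trihydroxy-2-(4-hydroxyphenyl)chroman-4-yl]oxy}chromane-3,7,8-triol
Conditions: H2 (1 atm), Pd(OH)2/C, THF–MeOH, rt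
Reagents that add atoms: none
Why: Hydrogenolysis of the eight O-benzyl groups in a neutral medium should give the free octol, since benzyl ethers cleave faster than the hindered doubly secondary C4–O–C4 ether and the reaction is stopped once debenzylation is complete.

Compound list
1 | (S)-4-benzyloxazolidin-2-one | O=C1N[C@@H](Cc2ccccc2)CO1 | starting material
2 | (benzyloxy)acetyl chloride | O=C(Cl)COCc1ccccc1 | starting material
3 | (S)-4-benzyl-3-[(benzyloxy)acetyl]oxazolidin-2-one | O=C1OC[C@H](Cc2ccccc2)N1C(=O)COCc1ccccc1 | intermediate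
4 | 4-(benzyloxy)benzaldehyde | O=Cc1ccc(OCc2ccccc2)cc1 | starting material
5 | dibutylboron Z-enolate of 3 | CCCCB(CCCC)O/C(=C\OCc1ccccc1)N1C(=O)OC[C@@H]1Cc1ccccc1 | intermediate (not isolated)
6 | (S)-4-benzyl-3-[(2S,3R)-2-(benzyloxy)-3-[4-(benzyloxy)phenyl]-3-hydroxypropanoyl]oxazolidin-2-one | O=C1OC[C@H](Cc2ccccc2)N1C(=O)[C@@H](OCc1ccccc1)[C@H](O)c1ccc(OCc2ccccc2)cc1 | intermediate
7 | (2S,3R)-2-(benzyloxy)-3-[4-(benzyloxy)phenyl]-3-hydroxy-N-methoxy-N-methylpropanamide | CON(C)C(=O)[C@@H](OCc1ccccc1)[C@H](O)c1ccc(OCc2ccccc2)cc1 | intermediate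
8 | (2S,3R)-2-(benzyloxy)-3-[4-(benzyloxy)phenyl]-N-methoxy-N-methyl-3-[(triethylsilyl)oxy]propanamide | CON(C)C(=O)[C@@H](OCc1ccccc1)[C@H](O[Si](CC)(CC)CC)c1ccc(OCc2ccccc2)cc1 | intermediate
9 | 3-fluorobenzene-1,2-diol | Oc1cccc(F)c1O | starting material
10 | 1,2-bis(benzyloxy)-3-fluorobenzene | Fc1cccc(OCc2ccccc2)c1OCc1ccccc1 | intermediate
11 | [3,4-bis(benzyloxy)-2-fluorophenyl]lithium | [Li]c1ccc(OCc2ccccc2)c(OCc2ccccc2)c1F | intermediate (not isolated)
12 | (2S,3R)-2-(benzyloxy)-1-[3,4-bis(benzyloxy)-2-fluorophenyl]-3-[4-(benzyloxy)phenyl]-3-[(triethylsilyl)oxy]propan-1-one | O=C(c1ccc(OCc2ccccc2)c(OCc2ccccc2)c1F)[C@@H](OCc1ccccc1)[C@H](O[Si](CC)(CC)CC)c1ccc(OCc2ccccc2)cc1 | intermediate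
13 | (1R,2R,3R)-2-(benzyloxy)-1-[3,4-bis(benzyloxy)-2-fluorophenyl]-3-[4-(benzyloxy)phenyl]-3-[(triethylsilyl)oxy]propan-1-ol | O[C@H](c1ccc(OCc2ccccc2)c(OCc2ccccc2)c1F)[C@@H](OCc1ccccc1)[C@H](O[Si](CC)(CC)CC)c1ccc(OCc2ccccc2)cc1 | intermediate
14 | (1R,2S,3R)-2-(benzyloxy)-1-[3,4-bis(benzyloxy)-2-fluorophenyl]-3-[4-(benzyloxy)phenyl]propane-1,3-diol | O[C@H](c1ccc(OCc2ccccc2)c(OCc2ccccc2)c1F)[C@@H](OCc1ccccc1)[C@H](O)c1ccc(OCc2ccccc2)cc1 | intermediate
15 | (2R,3R,4R)-3,7,8-tris(benzyloxy)-2-[4-(benzyloxy)phenyl]chroman-4-ol (unit A alcohol) | O[C@@H]1c2ccc(OCc3ccccc3)c(OCc3ccccc3)c2O[C@H](c2ccc(OCc3ccccc3)cc2)[C@@H]1OCc1ccccc1 | intermediate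
16 | (2S,3R)-2-(benzyloxy)-3-[4-(benzyloxy)phenyl]-3-[(triethylsilyl)oxy]propanal | O=C[C@@H](OCc1ccccc1)[C@H](O[Si](CC)(CC)CC)c1ccc(OCc2ccccc2)cc1 | intermediate
17 | ethyl (2E,4R,5R)-4-(benzyloxy)-5-[4-(benzyloxy)phenyl]-5-[(triethylsilyl)oxy]pent-2-enoate | CCOC(=O)/C=C/[C@@H](OCc1ccccc1)[C@H](O[Si](CC)(CC)CC)c1ccc(OCc2ccccc2)cc1 | intermediate
18 | (2E,4R,5R)-4-(benzyloxy)-5-[4-(benzyloxy)phenyl]-5-[(triethylsilyl)oxy]pent-2-en-1-ol | OC/C=C/[C@@H](OCc1ccccc1)[C@H](O[Si](CC)(CC)CC)c1ccc(OCc2ccccc2)cc1 | intermediate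
19 | tert-butyl (2E,4R,5R)-4-(benzyloxy)-5-[4-(benzyloxy)phenyl]-5-[(triethylsilyl)oxy]pent-2-en-1-yl carbonate | CC(C)(C)OC(=O)OC/C=C/[C@@H](OCc1ccccc1)[C@H](O[Si](CC)(CC)CC)c1ccc(OCc2ccccc2)cc1 | intermediate
20 | (2R,3R,4R)-3,7,8-tris(benzyloxy)-2-[4-(benzyloxy)phenyl]-4-{[(3R,4R,5R)-4-(benzyloxy)-5-[4-(benzyloxy)phenyl]-5-[(triethylsilyl)oxy]pent-1-en-3-yl]oxy}chromane | C=C[C@@H](O[C@@H]1c2ccc(OCc3ccccc3)c(OCc3ccccc3)c2O[C@H](c2ccc(OCc3ccccc3)cc2)[C@@H]1OCc1ccccc1)[C@@H](OCc1ccccc1)[C@H](O[Si](CC)(CC)CC)c1ccc(OCc2ccccc2)cc1 | intermediate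
21 | vicinal diol from osmylation of the vinyl group of 20 (both epimers at the new carbinol) | OCC(O)[C@@H](O[C@@H]1c2ccc(OCc3ccccc3)c(OCc3ccccc3)c2O[C@H](c2ccc(OCc3ccccc3)cc2)[C@@H]1OCc1ccccc1)[C@@H](OCc1ccccc1)[C@H](O[Si](CC)(CC)CC)c1ccc(OCc2ccccc2)cc1 | intermediate (not isolated)
22 | (2S,3R,4R)-3-(benzyloxy)-4-[4-(benzyloxy)phenyl]-2-{[(2R,3R,4R)-3,7,8-tris(benzyloxy)-2-[4-(benzyloxy)phenyl]chroman-4-yl]oxy}-4-[(triethylsilyl)oxy]butanal | O=C[C@@H](O[C@@H]1c2ccc(OCc3ccccc3)c(OCc3ccccc3)c2O[C@H](c2ccc(OCc3ccccc3)cc2)[C@@H]1OCc1ccccc1)[C@@H](OCc1ccccc1)[C@H](O[Si](CC)(CC)CC)c1ccc(OCc2ccccc2)cc1 | intermediate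
23 | dibromomethane | BrCBr | starting material
24 | tributyltin chloride | CCCC[Sn](Cl)(CCCC)CCCC | starting material
25 | dibromomethyllithium | [Li]C(Br)Br | intermediate (not isolated)
26 | tributyl(dibromomethyl)stannane | CCCC[Sn](CCCC)(CCCC)C(Br)Br | intermediate
27 | tributyl[(1E,3R,4R,5R)-4-(benzyloxy)-5-[4-(benzyloxy)phenyl]-3-{[(2R,3R,4R)-3,7,8-tris(benzyloxy)-2-[4-(benzyloxy)phenyl]chroman-4-yl]oxy}-5-[(triethylsilyl)oxy]pent-1-en-1-yl]stannane | CCCC[Sn](CCCC)(CCCC)/C=C/[C@@H](O[C@@H]1c2ccc(OCc3ccccc3)c(OCc3ccccc3)c2O[C@H](c2ccc(OCc3ccccc3)cc2)[C@@H]1OCc1ccccc1)[C@@H](OCc1ccccc1)[C@H](O[Si](CC)(CC)CC)c1ccc(OCc2ccccc2)cc1 | intermediate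
28 | squaric acid (3,4-dihydroxycyclobut-3-ene-1,2-dione) | OC1=C(O)C(=O)C1=O | starting material
29 | 3,4-bis(benzyloxy)cyclobut-3-ene-1,2-dione | O=C1C(=O)C(OCc2ccccc2)=C1OCc1ccccc1 | intermediate
30 | 2,3-bis(benzyloxy)-4-hydroxycyclobut-2-en-1-one (racemic) | O=C1C(OCc2ccccc2)=C(OCc2ccccc2)C1O | intermediate
31 | 2,3-bis(benzyloxy)-4-chlorocyclobut-2-en-1-one (racemic) | O=C1C(OCc2ccccc2)=C(OCc2ccccc2)C1Cl | intermediate
32 | 2,3-bis(benzyloxy)-4-alkenylcyclobut-2-en-1-one carrying the chain of 27 at C4 (both epimers at the ring carbon) | O=C1C(OCc2ccccc2)=C(OCc2ccccc2)C1/C=C/[C@@H](O[C@@H]1c2ccc(OCc3ccccc3)c(OCc3ccccc3)c2O[C@H](c2ccc(OCc3ccccc3)cc2)[C@@H]1OCc1ccccc1)[C@@H](OCc1ccccc1)[C@H](O[Si](CC)(CC)CC)c1ccc(OCc2ccccc2)cc1 | intermediate (not isolated)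
33 | 2,3-bis(benzyloxy)hexa-1,3,5-trien-1-one (dienylketene) carrying the chain at C6, ketene and alkenyl groups cis on the central double bond | O=C=C(OCc1ccccc1)/C(OCc1ccccc1)=C\C=C\[C@@H](O[C@@H]1c2ccc(OCc3ccccc3)c(OCc3ccccc3)c2O[C@H](c2ccc(OCc3ccccc3)cc2)[C@@H]1OCc1ccccc1)[C@@H](OCc1ccccc1)[C@H](O[Si](CC)(CC)CC)c1ccc(OCc2ccccc2)cc1 | intermediate (not isolated)
34 | 2,3-bis(benzyloxy)cyclohexa-2,4-dien-1-one carrying the chain at C6 (both epimers at C6) | O=C1C(OCc2ccccc2)=C(OCc2ccccc2)C=CC1[C@@H](O[C@@H]1c2ccc(OCc3ccccc3)c(OCc3ccccc3)c2O[C@H](c2ccc(OCc3ccccc3)cc2)[C@@H]1OCc1ccccc1)[C@@H](OCc1ccccc1)[C@H](O[Si](CC)(CC)CC)c1ccc(OCc2ccccc2)cc1 | intermediate (not isolated)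
35 | 2,3-bis(benzyloxy)-6-[(1R,2R,3R)-2-(benzyloxy)-3-[4-(benzyloxy)phenyl]-1-{[(2R,3R,4R)-3,7,8-tris(benzyloxy)-2-[4-(benzyloxy)phenyl]chroman-4-yl]oxy}-3-[(triethylsilyl)oxy]propyl]phenol | Oc1c(OCc2ccccc2)c(OCc2ccccc2)ccc1[C@@H](O[C@@H]1c2ccc(OCc3ccccc3)c(OCc3ccccc3)c2O[C@H](c2ccc(OCc3ccccc3)cc2)[C@@H]1OCc1ccccc1)[C@@H](OCc1ccccc1)[C@H](O[Si](CC)(CC)CC)c1ccc(OCc2ccccc2)cc1 | intermediate
36 | 2,3-bis(benzyloxy)-6-[(1R,2S,3R)-2-(benzyloxy)-3-[4-(benzyloxy)phenyl]-3-hydroxy-1-{[(2R,3R,4R)-3,7,8-tris(benzyloxy)-2-[4-(benzyloxy)phenyl]chroman-4-yl]oxy}propyl]phenol | Oc1c(OCc2ccccc2)c(OCc2ccccc2)ccc1[C@@H](O[C@@H]1c2ccc(OCc3ccccc3)c(OCc3ccccc3)c2O[C@H](c2ccc(OCc3ccccc3)cc2)[C@@H]1OCc1ccccc1)[C@@H](OCc1ccccc1)[C@H](O)c1ccc(OCc2ccccc2)cc1 | intermediate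
37 | (2R,3R,4R)-3,7,8-tris(benzyloxy)-2-[4-(benzyloxy)phenyl]-4-{[(2S,3R,4R)-3,7,8-tris(benzyloxy)-2-[4-(benzyloxy)phenyl]chroman-4-yl]oxy}chromane | c1ccccc1COc1ccc(cc1)[C@H]1Oc2c(ccc(OCc3ccccc3)c2OCc2ccccc2)[C@@H](O[C@@H]2c3ccc(OCc4ccccc4)c(OCc4ccccc4)c3O[C@@H](c3ccc(OCc4ccccc4)cc3)[C@@H]2OCc2ccccc2)[C@H]1OCc1ccccc1 | intermediate
38 | (2R,3R,4R)-2-(4-hydroxyphenyl)-4-{[(2S,3R,4R)-3,7,8-trihydroxy-2-(4-hydroxyphenyl)chroman-4-yl]oxy}chromane-3,7,8-triol | Oc1ccc([C@H]2Oc3c(ccc(O)c3O)[C@@H](O[C@@H]3c4ccc(O)c(O)c4O[C@@H](c4ccc(O)cc4)[C@@H]3O)[C@H]2O)cc1 | target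

Total step count: 24. Longest linear sequence: 15 steps (1 → 3 → 6 → 7 → 8 → 12 → 13 → 14 → 15 → 20 → 22 → 27 → 35 → 36 → 37 → 38).

Steps most likely to fail

Step 21. The chlorocyclobutenone may ionise or lose benzyl chloride before oxidative addition, transmetalation of the crowded γ-alkoxy alkenylstannane may be slow, and outward ring opening may divert the ketene to oligomers. The fallback sets out from 27 and 29. Tin–lithium exchange on 27 (n-BuLi, THF, −78 °C) and 1,2-addition of the alkenyllithium to dibenzyl squarate 29 should give the 4-alkenyl-4-hydroxycyclobutenone F1. Thermolysis in toluene at 110 °C (Moore rearrangement: the hydroxyl rotates outward, the alkenyl group inward, then 6π closure) should give the hydroquinone F2, which carries one extra hydroxyl at C6. This unhindered hydroxyl is triflated selectively (PhNTf2, Et3N, CH2Cl2) to the monotriflate F3. Palladium-catalysed formate reduction (Pd(OAc)2, PPh3, HCO2H, Et3N, DMF, 60 °C) then removes it and the route is rejoined at phenol 35.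

Step 14. The hindered secondary alkoxide of 15 may attack the allyl-iridium intermediate too slowly, so that elimination to a diene or attack at the unsubstituted terminus takes over, and mismatched double stereodifferentiation may erode control at the new centre. The fallback sets out from 18 and 15. Alcohol 18 is converted with 4-nitrophenyl chloroformate and pyridine into the 4-nitrophenyl carbonate F4, which acylates the lithium alkoxide of 15 to give the mixed dialkyl carbonate F5. The same [Ir(cod)Cl]2–phosphoramidite catalyst then effects decarboxylative allylic etherification. Here the alkoxide is released only as the counter-ion of the allyl-iridium cation, so it recombines at the branched terminus without a competing nucleophile, and the route is rejoined at 20.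

Step 17. Addition of the bulky geminal dichromium reagent to the hindered α,β-dialkoxy aldehyde may be slow, leaving time for β-elimination of benzyl alcohol or for erosion of E selectivity. The fallback sets out from 22. Ohira–Bestmann homologation (dimethyl (1-diazo-2-oxopropyl)phosphonate, K2CO3, MeOH, 0 °C) should give the terminal alkyne F6. Palladium-catalysed syn-hydrostannation (Bu3SnH, PdCl2(PPh3)2, THF, 0 °C) places tin at the unhindered terminus and rejoins the route at the E-stannane 27.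

Further compounds
F1 | step 21 | 2,3-bis(benzyloxy)-4-hydroxy-4-alkenylcyclobut-2-en-1-one carrying the chain of 27 (both epimers at the carbinol) | O=C1C(OCc2ccccc2)=C(OCc2ccccc2)C1(O)/C=C/[C@@H](O[C@@H]1c2ccc(OCc3ccccc3)c(OCc3ccccc3)c2O[C@H](c2ccc(OCc3ccccc3)cc2)[C@@H]1OCc1ccccc1)[C@@H](OCc1ccccc1)[C@H](O[Si](CC)(CC)CC)c1ccc(OCc2ccccc2)cc1
F2 | step 21 | 2,3-bis(benzyloxy)benzene-1,4-diol carrying the chain of 35 at C6 (hydroquinone) | Oc1c(OCc2ccccc2)c(OCc2ccccc2)c(O)cc1[C@@H](O[C@@H]1c2ccc(OCc3ccccc3)c(OCc3ccccc3)c2O[C@H](c2ccc(OCc3ccccc3)cc2)[C@@H]1OCc1ccccc1)[C@@H](OCc1ccccc1)[C@H](O[Si](CC)(CC)CC)c1ccc(OCc2ccccc2)cc1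
F3 | step 21 | monotriflate of F2 at the hydroxyl para to the chain-flanked hydroxyl | Oc1c(OCc2ccccc2)c(OCc2ccccc2)c(OS(=O)(=O)C(F)(F)F)cc1[C@@H](O[C@@H]1c2ccc(OCc3ccccc3)c(OCc3ccccc3)c2O[C@H](c2ccc(OCc3ccccc3)cc2)[C@@H]1OCc1ccccc1)[C@@H](OCc1ccccc1)[C@H](O[Si](CC)(CC)CC)c1ccc(OCc2ccccc2)cc1
F4 | step 14 | 4-nitrophenyl carbonate of 18 | O=C(Oc1ccc([N+](=O)[O-])cc1)OC/C=C/[C@@H](OCc1ccccc1)[C@H](O[Si](CC)(CC)CC)c1ccc(OCc2ccccc2)cc1
F5 | step 14 | mixed carbonate of 15 (at O4) and 18 | O=C(OC/C=C/[C@@H](OCc1ccccc1)[C@H](O[Si](CC)(CC)CC)c1ccc(OCc2ccccc2)cc1)O[C@@H]1c2ccc(OCc3ccccc3)c(OCc3ccccc3)c2O[C@H](c2ccc(OCc3ccccc3)cc2)[C@@H]1OCc1ccccc1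
F6 | step 17 | terminal alkyne from 22 (ethynyl in place of formyl) | C#C[C@@H](O[C@@H]1c2ccc(OCc3ccccc3)c(OCc3ccccc3)c2O[C@H](c2ccc(OCc3ccccc3)cc2)[C@@H]1OCc1ccccc1)[C@@H](OCc1ccccc1)[C@H](O[Si](CC)(CC)CC)c1ccc(OCc2ccccc2)cc1
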